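## Structural features

Abruquinone B (21) is an isoflavan quinone. A chroman (3,4-dihydro-2H-1-benzopyran), made of the aromatic ring A with methoxy groups at C6, C7 and C8 and the dihydropyran ring C (O1, C2, C3, C4), carries at C3 a 2,3-dimethoxy-1,4-benzoquinone, ring B, through the single bond C3–C1'. Ring B is fully differentiated: carbonyls at C2' and C5', methoxy groups at C3' and C4', and one hydrogen at C6', so that C2'–C5' form a run of four contiguous oxygenated carbons. The only stereocentre is C3 (S); it has no stereogenic neighbour and sits between C2 (OCH2), C4 (benzylic CH2) and C1'. The fragile points are the C3–H bond, which is allylic to C1'=C6' and vinylogously alpha to the C5' carbonyl, so that base or strong acid can tautomerise the quinone to a quinone methide and erase the stereocentre. In addition, O1 lies beta to C3 and can leave if C3 ever becomes carbanionic, the quinone is an electrophile and an oxidant, and ring A is electron-rich and oxidisable. The real difficulty is therefore not the skeleton but joining a regiodefined, fully oxygenated quinone to a configurationally labile tertiary centre as one enantiomer. The key step exploits the fact that C2', C3', C4' and C5' with their four oxygens map atom for atom onto dimethyl squarate, while C1' and C6' are a 1,1-disubstituted vinyl group on C3; ring B can then be closed at C5'–C6' by heat alone. The CIP descriptor of C3 changes along the route without any change in spatial arrangement: it is 3R whenever the C3 substituent outranks C2 (compounds 8–12) and 3S otherwise (13, 15–21).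

## Logic of the disconnections

21 ⇒ 20. No skeletal bond is cut; the carbonyls at C2' and C5' are taken back to hydroxyl groups. The quinone is what makes C3–H labile, so it should exist only in the last flask. The gain is a robust aromatic ring B in the preceding step. The forward step must use a neutral oxidant that leaves ring A alone.

20 ⇒ 17 (key disconnection). The C5'–C6' bond of ring B is cut and C2' and C5' are re-joined on paper as the carbinol and carbonyl carbons of a four-membered ring, the reverse of an electrocyclic ring expansion passing through 18 and 19. The cut is placed here because the four oxygenated carbons then form one small ring with all oxygens in place. The gain is the loss of the fully substituted ring B in one operation. The forward step must run thermally without acid or base, with the hydroxyl rotating outward so that the vinyl terminus meets the ketene carbon.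

17 ⇒ 16 + 14. The C1'–C2' bond between the vinyl carbon and the carbinol carbon is cut. This separates the whole oxygenated C4 unit as a commercial, symmetrical diketone and leaves a chroman with a two-carbon handle. The forward step must give a single 1,2-addition at low temperature by a vinyllithium that contains no residual alkyllithium.

16 ⇒ 15 ⇒ 13 ⇒ 12. No skeletal bond is cut; the C1'–Li bond is traced back through a sulfonylhydrazone to a ketone, so that C1'=C6' derives from an acetyl group. This avoids an alpha-chiral aldehyde and a vinyl halide and costs two operations. The forward steps must form the hydrazone without acid, and the second deprotonation must occur on the methyl group and not at C3–H.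

12 ⇒ 11 ⇒ 10 ⇒ 9 ⇒ 8. The C1'–C6' bond (carbonyl to methyl) is cut, returning to a carboxylic acid, which is the best handle for setting C3. The simplification is modest, but the acid is the substrate class with the most dependable asymmetric hydrogenation. The forward steps must give a single methyl addition through a chelated adduct and must not enolise towards C3.

8 ⇒ 7. No skeletal bond is cut; the hydrogens at C3 and C4 are removed to give the C3=C4 alkene. The stereocentre becomes the result of a catalyst-controlled addition of hydrogen to a flat, conjugated acid. The forward step must give high facial selectivity, and the ligand antipode must be chosen for the 3R acid.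

7 ⇒ 6 ⇒ 4 + 5. After an oxidation-level adjustment, the O1–C2 bond and the C3=C4 bond are cut. Ring C then falls apart into a salicylaldehyde and a three-carbon enal, which supplies C2, C3 and the carbon that ends as C1'. The forward step must add the phenoxide in a conjugate sense before the aldol condensation closes the ring.

4 ⇒ 3 ⇒ 2 ⇒ 1. The aryl–formyl bond (the future C4–C4a) is cut, and the phenolic oxygen (the future O1) is traced back to the formyl group of 1 by an aryl-to-oxygen migration. This is needed because 1 has the right three methoxy groups but no free phenol, so it cannot be the annulation partner itself. The forward steps must migrate the electron-rich aryl group in the oxidation and formylate only the one free ortho position.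

## Other disconnections considered

Alternative 1: The cut removes C3–C1' and C4–C4a together and leaves O1–C2 for a later etherification, with C2 added afterwards by one-carbon homologation.

- Forward key step: the boron ate complex from 2-ethenyl-4,4,5,5-tetramethyl-1,3,2-dioxaborolane A4 and [2,5-bis(benzyloxy)-3,4-dimethoxyphenyl]lithium A3 (from 1,4-bis(benzyloxy)-5-bromo-2,3-dimethoxybenzene A5 by halogen–lithium exchange) would react with 2-(methoxymethoxy)-3,4,5-trimethoxyphenyl trifluoromethanesulfonate A2 under Pd(OAc)2 and a chiral MandyPhos ligand. The arylpalladium species would induce a 1,2-shift of the ring B aryl group from boron to carbon, and reductive elimination would attach ring A, giving the secondary boronate A1.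
- In its favour: the stereocentre is set catalytically in the same event that joins both arenes, the route is convergent, and no intermediate has a carbonyl next to the stereocentre. On this last point it is better than the chosen plan.
- Against it: both aryl partners carry ortho substituents, which slows the migration and the oxidative addition of an electron-rich triflate. Lithium halide from the exchange is expected to interfere with the catalyst. C2 is missing from A1, so homologation of the boronate, oxidation of the C–B bond, removal of the acetal, Mitsunobu closure of ring C and hydrogenolysis of two benzyl ethers are all still needed before 20 is reached. A2 and A5 each need several steps of their own.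
- Comparison: ring B arrives ready-made, where the chosen plan builds it from 14; stereocontrol is catalyst-based in both; the end game through 20 is the same. On step economy it is estimated at about fifteen operations with a longest linear sequence near twelve, so it is not shorter than the chosen plan.

Alternative 2: The cut removes C4a–C8a and O1–C2, so that ring A and ring C are both made late and the squarate supplies C6, C7, C8 and C8a.

- Forward key step: heating 4-{(1E,4S)-4-[2,5-bis(benzyloxy)-3,4-dimethoxyphenyl]-5-[(methanesulfonyl)oxy]pent-1-en-1-yl}-2,3,4-trimethoxycyclobut-2-en-1-one A7 would open the four-membered ring to a dienylketene. Its 6π closure onto the substituted alkene terminus would form ring A as a phenol, and Cs2CO3 added afterwards would let the phenoxide displace the mesylate, closing ring C to (3S)-3-[2,5-bis(benzyloxy)-3,4-dimethoxyphenyl]-6,7,8-trimethoxychroman A6.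
- In its favour: it uses the same dependable pericyclic manifold as the chosen plan (an equal point), the three methoxy groups and the ring oxygen of ring A map well onto the squarate, and two rings are closed in one flask (a better point).
- Against it: the stereocentre has to be made beforehand in an open chain that already carries ring B, by an auxiliary or a separate asymmetric step. The primary mesylate is beta to a benzylic methine, and elimination to a styrene under carbonate or at the thermolysis temperature is a real risk. The closure takes place at a substituted alkene carbon and not at a free CH2. Ring B must be brought in as a protected hydroquinone and unmasked at the end, two steps after the key step where the chosen plan needs one.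
- Comparison: the chosen plan uses the squarate for the harder ring, the fully substituted quinone, needs no protecting group and takes ring A from a cheap aldehyde. Alternative 2 is estimated at roughly fifteen steps.

Alternative 3: The cut removes C3–C1' together with a temporary C4–O bond to the C2' oxygen.

- Forward key step: 6,7,8-trimethoxy-2H-chromene A9 and 2,3-dimethoxy-1,4-benzoquinone A10 would combine under a chiral titanium diolate of the TADDOL type (from TiCl4 and Ti(OiPr)4) in a formal (3+2) annulation to the cis-fused pterocarpan (6aS,11aS)-8-hydroxy-2,3,4,9,10-pentamethoxypterocarpan A8. Hydrogenolysis of the benzylic C–O bond would give 20 and oxidation would give 21.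
- In its favour: it is the shortest plan by far. A10 is symmetrical, so there is no regiochemical question; it could come from 3 by oxidation, and A9 from 3 in two steps by O-propargylation and thermal rearrangement, for an estimated seven steps in all. Ring B arrives with every atom in place. On step economy and convergence it is clearly better than the chosen plan.
- Against it: enantiocontrol rests on a stoichiometric chiral Lewis acid whose selectivity is known to depend on the substrate. The very electron-rich chromene A9 is prone to acid-promoted oligomerisation and to competing (2+2) and (5+2) pathways. A10 offers two chelating sites to the titanium centre.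
- Comparison: the mechanism is polar and stepwise under a strong Lewis acid, where the chosen plan closes ring B by a neutral pericyclic reaction and sets C3 by catalytic hydrogenation with a more predictable selectivity. Both plans pass through 20 and finish with the same oxidation, an equal point.

Key step: step 10

Assumption: the antipode of the spiro phosphine–oxazoline ligand that delivers (3R)-8 in step 5 is taken to be (Sa,S); the sense of induction is assigned by analogy, would be confirmed on 8 before it is carried on, and the other antipode is equally accessible.

Remark: the connectivity of 17 and 20 was re-derived atom by atom from 21 and needs no correction. Two points need care: the descriptor change noted above (the acid is 3R, the target 3S), and the fact that 1 must first be converted into salicylaldehyde 4 (steps 1 and 2) before acrolein can be used.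

## Steps

Step 1
Reactants: 1 2,3,4-trimethoxybenzaldehyde
Product: 3 2,3,4-trimethoxyphenol, via 2,3,4-trimethoxyphenyl formate 2 (not isolated)
Conditions: 30% aq H2O2, cat. H2SO4, MeOH, 0 °C to rt
Reagents that add atoms: hydrogen peroxide, OO
Why: Acid-catalysed Dakin (Baeyer–Villiger type) oxidation: the perhemiacetal of the electron-rich aldehyde rearranges with aryl migration to formate 2, which methanol cleaves under the same acid to phenol 3. The ortho and para methoxy groups make aryl migration the dominant path over hydride migration.

Step 2
Reactants: 3 2,3,4-trimethoxyphenol
Product: 4 2-hydroxy-3,4,5-trimethoxybenzaldehyde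
Conditions: MgCl2, Et3N, (CH2O)n, MeCN, reflux; dilute aq HCl
Reagents that add atoms: paraformaldehyde (as formaldehyde), C=O
Why: Magnesium-mediated ortho-formylation of a phenol (Casnati–Skattebøl): the ArOMgCl phenoxide delivers formaldehyde to the only free ortho position and the benzylic alkoxide is oxidised by a second formaldehyde through hydride transfer. The para position carries a methoxy group, so a single regioisomer is expected.

Step 3
Reactants: 4 2-hydroxy-3,4,5-trimethoxybenzaldehyde; 5 acrolein
Product: 6 6,7,8-trimethoxy-2H-chromene-3-carbaldehyde
Conditions: K2CO3, 1,4-dioxane, reflux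
Reagents that add atoms: none
Why: Domino oxa-Michael addition and intramolecular aldol condensation of a salicylaldehyde with an enal, the standard entry to 2H-chromene-3-carbaldehydes. The phenoxide adds to the beta carbon of 5, the resulting enolate closes on the aryl aldehyde and water is lost to give the conjugated C3=C4 bond.

Step 4
Reactants: 6 6,7,8-trimethoxy-2H-chromene-3-carbaldehyde
Product: 7 6,7,8-trimethoxy-2H-chromene-3-carboxylic acid
Conditions: NaClO2, NaH2PO4, 2-methyl-2-butene, t-BuOH/H2O, rt
Reagents that add atoms: sodium chlorite, [Na+].[O-]Cl=O
Why: Pinnick oxidation converts the enal to the acid without touching the C3=C4 bond. The alkene scavenger removes HOCl before it can chlorinate the electron-rich ring A.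

Step 5
Reactants: 7 6,7,8-trimethoxy-2H-chromene-3-carboxylic acid
Product: 8 (3R)-6,7,8-trimethoxychroman-3-carboxylic acid
Conditions: H2 (6 atm), [Ir(cod)((Sa,S)-SIPHOX)]BArF (1 mol %; SIPHOX = spirobiindane phosphine–oxazoline, BArF = tetrakis[3,5-bis(trifluoromethyl)phenyl]borate), Et3N (0.5 equiv), MeOH, rt; dilute aq HCl
Reagents that add atoms: none
Why: Carboxylate-directed iridium-catalysed asymmetric hydrogenation of a trisubstituted unsaturated acid: the carboxylate anchors the substrate on the metal and the chiral spiro ligand selects the alkene face, which sets C3 (3R by CIP here, the same spatial sense as 3S in 21). Enantiopurity can be raised by crystallising 8 as an amine salt before it is carried on.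

Step 6
Reactants: 8 (3R)-6,7,8-trimethoxychroman-3-carboxylic acid
Product: 10 (3R)-N,6,7,8-tetramethoxy-N-methylchroman-3-carboxamide, via acyl imidazolide 9 (not isolated)
Conditions: CDI, CH2Cl2, rt; then MeNHOMe·HCl, rt
Reagents that add atoms: N,O-dimethylhydroxylamine hydrochloride, CNOC.Cl; 1,1'-carbonyldiimidazole, O=C(n1ccnc1)n1ccnc1 (its atoms stay only in 9)
Why: Weinreb amide formation through acyl imidazolide 9. The activation is close to neutral and the imidazole set free is too weak a base to remove C3–H next to the carbonyl.

Step 7
Reactants: 10 (3R)-N,6,7,8-tetramethoxy-N-methylchroman-3-carboxamide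
Product: 12 1-[(3R)-6,7,8-trimethoxychroman-3-yl]ethan-1-one, via magnesium hemiaminal salt 11 (not isolated)
Conditions: MeMgBr, THF, −20 to 0 °C; cold aq NH4Cl
Reagents that add atoms: methylmagnesium bromide, C[Mg]Br
Why: Weinreb ketone synthesis: MeMgBr adds once to give the chelated tetrahedral salt 11, which persists until the cold quench, so no tertiary alcohol forms and no enolate is generated at C3. The methyl carbon introduced here becomes C6' of ring B.

Step 8
Reactants: 12 1-[(3R)-6,7,8-trimethoxychroman-3-yl]ethan-1-one
Product: 13 N'-{(1E)-1-[(3S)-6,7,8-trimethoxychroman-3-yl]ethylidene}-2,4,6-tri(propan-2-yl)benzenesulfonohydrazide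
Conditions: 2,4,6-triisopropylbenzenesulfonohydrazide, THF, rt, no acid
Reagents that add atoms: 2,4,6-tri(propan-2-yl)benzenesulfonohydrazide, NNS(=O)(=O)c1c(C(C)C)cc(C(C)C)cc1C(C)C
Why: Condensation of a methyl ketone with an arenesulfonyl hydrazide, run without acid at ambient temperature to avoid ene-hydrazine tautomerisation towards C3. The bulky chromanyl group should enforce the E geometry, which places the sulfonamide nitrogen syn to the methyl group; the descriptor becomes 3S only because the C=N carbon ranks below C2.

Step 9
Reactants: 13 N'-{(1E)-1-[(3S)-6,7,8-trimethoxychroman-3-yl]ethylidene}-2,4,6-tri(propan-2-yl)benzenesulfonohydrazide; 14 dimethyl squarate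
Product: 17 4-hydroxy-2,3-dimethoxy-4-{1-[(3S)-6,7,8-trimethoxychroman-3-yl]ethenyl}cyclobut-2-en-1-one (either configuration at the carbinol carbon), via dilithiated hydrazone 15 (not isolated), via vinyllithium 16 (not isolated)
Conditions: n-BuLi (2.05 equiv), THF, −78 °C; 0 °C until N2 evolution stops; −78 °C, 14; aq NH4Cl at −78 °C
Reagents that add atoms: none
Why: Shapiro reaction followed by 1,2-addition of a vinyllithium to a squarate ester: N–H and then syn-alpha (methyl) deprotonation gives 15, which on warming loses arenesulfinate and N2 to give 16, and 16 adds once to one carbonyl of 14 at −78 °C. Deprotonation at CH3 and not at C3–H follows from the syn-directing E hydrazone and from kinetic acidity, and the triisopropylphenyl group resists ortho-lithiation. The new carbinol centre forms without control and is erased in step 10.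

Step 10
Reactants: 17 4-hydroxy-2,3-dimethoxy-4-{1-[(3S)-6,7,8-trimethoxychroman-3-yl]ethenyl}cyclobut-2-en-1-one
Product: 20 (3S)-3-(2,5-dihydroxy-3,4-dimethoxyphenyl)-6,7,8-trimethoxychroman, via dienylketene 18 (not isolated), via cyclohexadienone 19 (not isolated)
Conditions: degassed toluene, high dilution, 110 °C, argon
Reagents that add atoms: none
Why: Heating 17 triggers thermal conrotatory 4π electrocyclic opening of the bond between the carbonyl and the carbinol carbon of the cyclobutenone (C5'–C2' in target numbering); the hydroxyl, the stronger donor, rotates outward, so the ethenyl group turns inward and dienylketene 18 forms with the ketene and the vinyl CH2 on the same side. Thermal disrotatory 6π electrocyclisation then joins the ketene carbon (C5') to the unsubstituted methylene terminus (C6'), closing ring B as a six-membered carbocycle in cyclohexa-2,4-dienone 19. Enolisation of the C6' methylene of 19 is driven by aromatisation and gives hydroquinone 20. The closest known reaction type is the thermal rearrangement of 4-alkenyl- and 4-aryl-4-hydroxycyclobutenones derived from squarate esters to hydroquinones. No stereocentre is created: the carbinol centre of 17 is destroyed in the ring opening, both epimers converge on 18, and C3 is a spectator one bond away from the reacting π system. The step needs torquoselectivity (hydroxyl outward) and C–C closure in preference to attack of the hydroxyl oxygen on the ketene; the first is secured by the donor hydroxyl, the second by the sterically free CH2 terminus held next to the ketene and by high dilution. Regiochemistry is fixed by connectivity, because only the bond between the carbonyl and the carbinol carbon can open and each squarate carbon keeps its oxygen. The medium is neutral and free of oxygen, so C3–H should not exchange and 20 should not be oxidised prematurely.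

Step 11
Reactants: 20 (3S)-3-(2,5-dihydroxy-3,4-dimethoxyphenyl)-6,7,8-trimethoxychroman
Product: 21 abruquinone B, 2,3-dimethoxy-5-[(3S)-6,7,8-trimethoxychroman-3-yl]cyclohexa-2,5-diene-1,4-dione
Conditions: Ag2O, Na2SO4, Et2O, rt, dark; filtration through Celite
Reagents that add atoms: none
Why: Oxidation of a hydroquinone to the para-quinone by Ag2O under neutral, anhydrous conditions. The mild heterogeneous oxidant should leave ring A untouched, and no acid or base is present that could tautomerise the quinone through C3–H.

## Compound list

1 | 2,3,4-trimethoxybenzaldehyde | COc1ccc(C=O)c(OC)c1OC | starting material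
2 | 2,3,4-trimethoxyphenyl formate | COc1ccc(OC=O)c(OC)c1OC | intermediate (not isolated)
3 | 2,3,4-trimethoxyphenol | COc1ccc(O)c(OC)c1OC | intermediate
4 | 2-hydroxy-3,4,5-trimethoxybenzaldehyde | COc1cc(C=O)c(O)c(OC)c1OC | intermediate
5 | acrolein (prop-2-enal) | C=CC=O | starting material
6 | 6,7,8-trimethoxy-2H-chromene-3-carbaldehyde | COc1cc2C=C(C=O)COc2c(OC)c1OC | intermediate
7 | 6,7,8-trimethoxy-2H-chromene-3-carboxylic acid | COc1cc2C=C(C(=O)O)COc2c(OC)c1OC | intermediate
8 | (3R)-6,7,8-trimethoxychroman-3-carboxylic acid | O=C(O)[C@H]1COc2c(cc(OC)c(OC)c2OC)C1 | intermediate
9 | 1H-imidazol-1-yl[(3R)-6,7,8-trimethoxychroman-3-yl]methanone | O=C([C@H]1COc2c(cc(OC)c(OC)c2OC)C1)n1ccnc1 | intermediate (not isolated)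
10 | (3R)-N,6,7,8-tetramethoxy-N-methylchroman-3-carboxamide | CON(C)C(=O)[C@H]1COc2c(cc(OC)c(OC)c2OC)C1 | intermediate
11 | bromomagnesium 1-[methoxy(methyl)amino]-1-[(3R)-6,7,8-trimethoxychroman-3-yl]ethan-1-olate (either configuration at the carbinol carbon) | CON(C)C(C)(O[Mg]Br)[C@H]1COc2c(cc(OC)c(OC)c2OC)C1 | intermediate (not isolated)
12 | 1-[(3R)-6,7,8-trimethoxychroman-3-yl]ethan-1-one | CC(=O)[C@H]1COc2c(cc(OC)c(OC)c2OC)C1 | intermediate
13 | N'-{(1E)-1-[(3S)-6,7,8-trimethoxychroman-3-yl]ethylidene}-2,4,6-tri(propan-2-yl)benzenesulfonohydrazide | C/C(=N\NS(=O)(=O)c1c(C(C)C)cc(C(C)C)cc1C(C)C)[C@H]1COc2c(cc(OC)c(OC)c2OC)C1 | intermediate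
14 | dimethyl squarate (3,4-dimethoxycyclobut-3-ene-1,2-dione) | COC1=C(OC)C(=O)C1=O | starting material
15 | N,C-dilithio derivative of 13 (lithium on the sulfonamide nitrogen and on the former methyl carbon) | [Li]C/C(=N\N([Li])S(=O)(=O)c1c(C(C)C)cc(C(C)C)cc1C(C)C)[C@H]1COc2c(cc(OC)c(OC)c2OC)C1 | intermediate (not isolated)
16 | {1-[(3S)-6,7,8-trimethoxychroman-3-yl]ethenyl}lithium | [Li]C(=C)[C@H]1COc2c(cc(OC)c(OC)c2OC)C1 | intermediate (not isolated)
17 | 4-hydroxy-2,3-dimethoxy-4-{1-[(3S)-6,7,8-trimethoxychroman-3-yl]ethenyl}cyclobut-2-en-1-one (carbinol carbon in either configuration) | COC1=C(OC)C(O)(C(=C)[C@H]2COc3c(cc(OC)c(OC)c3OC)C2)C1=O | intermediate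
18 | (3Z)-4-hydroxy-2,3-dimethoxy-5-[(3S)-6,7,8-trimethoxychroman-3-yl]hexa-1,3,5-trien-1-one | O=C=C(OC)/C(OC)=C(/O)C(=C)[C@H]1COc2c(cc(OC)c(OC)c2OC)C1 | intermediate (not isolated)
19 | 4-hydroxy-2,3-dimethoxy-5-[(3S)-6,7,8-trimethoxychroman-3-yl]cyclohexa-2,4-dien-1-one | O=C1CC([C@H]2COc3c(cc(OC)c(OC)c3OC)C2)=C(O)C(OC)=C1OC | intermediate (not isolated)
20 | (3S)-3-(2,5-dihydroxy-3,4-dimethoxyphenyl)-6,7,8-trimethoxychroman | COc1c(OC)c(O)c([C@H]2COc3c(cc(OC)c(OC)c3OC)C2)cc1O | intermediate
21 | abruquinone B, 2,3-dimethoxy-5-[(3S)-6,7,8-trimethoxychroman-3-yl]cyclohexa-2,5-diene-1,4-dione | COC1=C(OC)C(=O)C([C@H]2COc3c(cc(OC)c(OC)c3OC)C2)=CC1=O | target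

## Step count and least certain steps

Total step count: 11. Longest linear sequence: 11 steps (1 to 21; 5 and 14 are bought).

Step 10 (key step). The most likely failure is diversion of the ketene: ring opening with the ethenyl group outward followed by closure of the hydroxyl oxygen onto the ketene (lactonisation), or acylation of the phenolic product by unreacted ketene. Both arise because a free hydroxyl is present next to a strong electrophile. Partial aerial oxidation during heating would also complicate handling.

Fallback, from 17 back to 20: the tertiary hydroxyl is masked before heating. N-(Trimethylsilyl)imidazole in CH2Cl2 should convert 17 into 2,3-dimethoxy-4-{1-[(3S)-6,7,8-trimethoxychroman-3-yl]ethenyl}-4-[(trimethylsilyl)oxy]cyclobut-2-en-1-one F1. Thermolysis of F1 in toluene should follow the same 4π/6π path, with the silyloxy group outward and no hydroxyl to trap the ketene, giving (3S)-3-{5-hydroxy-3,4-dimethoxy-2-[(trimethylsilyl)oxy]phenyl}-6,7,8-trimethoxychroman F2. Dilute acetic acid in aqueous THF would remove the aryl silyl ether and return the route to 20.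

Step 9. The most likely failures are misdirected or incomplete metalation of 13 (deprotonation at C3–H, which would destroy the stereocentre and open the way to loss of the aryloxide), proton quench of 16 by the solvent during the warm-up, and addition of leftover n-BuLi to 14.

Fallback, from 10 back to 16: the vinyllithium is made by halogen–lithium exchange and not by hydrazone fragmentation. DIBAL-H at −78 °C should reduce 10 to (3R)-6,7,8-trimethoxychroman-3-carbaldehyde F3. CBr4/PPh3 would give (3S)-3-(2,2-dibromoethenyl)-6,7,8-trimethoxychroman F4. n-BuLi followed by water would give (3S)-3-ethynyl-6,7,8-trimethoxychroman F5. Bromoboration with B-bromo-9-borabicyclo[3.3.1]nonane and protonolysis with acetic acid would give the Markovnikov bromide (3R)-3-(1-bromoethenyl)-6,7,8-trimethoxychroman F6. t-BuLi (2 equiv) at −78 °C would then give 16, which is added to 14 as in step 9. This detour is longer and passes through the epimerisable aldehyde F3, which is why it is not the first choice.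

Step 8. The most likely failure is erosion of configurational purity at C3 through tautomerisation of the hydrazone (or of the ketone) towards the more substituted ene-hydrazine or enol during the condensation. Formation of some Z hydrazone would also misdirect the later deprotonation.

Fallback, from 12 back to 16, avoiding any hydrazone: kinetic deprotonation of 12 on the methyl group with LDA at −78 °C and trapping with N-phenylbis(trifluoromethanesulfonimide) should give 1-[(3R)-6,7,8-trimethoxychroman-3-yl]ethenyl trifluoromethanesulfonate F7. Stannylation with hexamethyldistannane, Pd(PPh3)4 and LiCl in THF would give trimethyl{1-[(3R)-6,7,8-trimethoxychroman-3-yl]ethenyl}stannane F8. Tin–lithium exchange with MeLi at −78 °C would give 16 for addition to 14.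

Step 5. The most likely failure is insufficient facial selectivity, or the opposite sense of induction, for this trimethoxy-substituted substrate, since the assignment of the ligand antipode rests on analogy.

Fallback, from 7 back to 8, replacing asymmetric catalysis by classical resolution: hydrogenation of 7 over Pd/C should give rac-6,7,8-trimethoxychroman-3-carboxylic acid F9. Crystallisation with 1-phenylethylamine (whichever enantiomer gives the less soluble salt with the 3R acid in a small screen) would give 1-phenylethan-1-aminium (3R)-6,7,8-trimethoxychroman-3-carboxylate F10. Dilute acid would then liberate 8.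

## Further compounds

F1 | step 10 | 2,3-dimethoxy-4-{1-[(3S)-6,7,8-trimethoxychroman-3-yl]ethenyl}-4-[(trimethylsilyl)oxy]cyclobut-2-en-1-one | COC1=C(OC)C(O[Si](C)(C)C)(C(=C)[C@H]2COc3c(cc(OC)c(OC)c3OC)C2)C1=O
F2 | step 10 | (3S)-3-{5-hydroxy-3,4-dimethoxy-2-[(trimethylsilyl)oxy]phenyl}-6,7,8-trimethoxychroman | COc1c(OC)c(O[Si](C)(C)C)c([C@H]2COc3c(cc(OC)c(OC)c3OC)C2)cc1O
F3 | step 9 | (3R)-6,7,8-trimethoxychroman-3-carbaldehyde | O=C[C@H]1COc2c(cc(OC)c(OC)c2OC)C1
F4 | step 9 | (3S)-3-(2,2-dibromoethenyl)-6,7,8-trimethoxychroman | BrC(Br)=C[C@H]1COc2c(cc(OC)c(OC)c2OC)C1
F5 | step 9 | (3S)-3-ethynyl-6,7,8-trimethoxychroman | C#C[C@H]1COc2c(cc(OC)c(OC)c2OC)C1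
F6 | step 9 | (3R)-3-(1-bromoethenyl)-6,7,8-trimethoxychroman | C=C(Br)[C@H]1COc2c(cc(OC)c(OC)c2OC)C1
F7 | step 8 | 1-[(3R)-6,7,8-trimethoxychroman-3-yl]ethenyl trifluoromethanesulfonate | C=C(OS(=O)(=O)C(F)(F)F)[C@H]1COc2c(cc(OC)c(OC)c2OC)C1
F8 | step 8 | trimethyl{1-[(3R)-6,7,8-trimethoxychroman-3-yl]ethenyl}stannane | C=C([Sn](C)(C)C)[C@H]1COc2c(cc(OC)c(OC)c2OC)C1
F9 | step 5 | rac-6,7,8-trimethoxychroman-3-carboxylic acid | O=C(O)C1COc2c(cc(OC)c(OC)c2OC)C1
F10 | step 5 | 1-phenylethan-1-aminium (3R)-6,7,8-trimethoxychroman-3-carboxylate (the structure does not show the hand of the amine) | CC([NH3+])c1ccccc1.[O-]C(=O)[C@H]1COc2c(cc(OC)c(OC)c2OC)C1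
A1 | alternative 1 | 2-{(1S)-1-[2,5-bis(benzyloxy)-3,4-dimethoxyphenyl]-2-[2-(methoxymethoxy)-3,4,5-trimethoxyphenyl]ethyl}-4,4,5,5-tetramethyl-1,3,2-dioxaborolane | COCOc1c(C[C@H](B2OC(C)(C)C(C)(C)O2)c2cc(OCc3ccccc3)c(OC)c(OC)c2OCc2ccccc2)cc(OC)c(OC)c1OC
A2 | alternative 1 | 2-(methoxymethoxy)-3,4,5-trimethoxyphenyl trifluoromethanesulfonate | COCOc1c(OS(=O)(=O)C(F)(F)F)cc(OC)c(OC)c1OC
A3 | alternative 1 | [2,5-bis(benzyloxy)-3,4-dimethoxyphenyl]lithium | [Li]c1cc(OCc2ccccc2)c(OC)c(OC)c1OCc1ccccc1
A4 | alternative 1 | 2-ethenyl-4,4,5,5-tetramethyl-1,3,2-dioxaborolane | C=CB1OC(C)(C)C(C)(C)O1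
A5 | alternative 1 | 1,4-bis(benzyloxy)-5-bromo-2,3-dimethoxybenzene | Brc1cc(OCc2ccccc2)c(OC)c(OC)c1OCc1ccccc1
A6 | alternative 2 | (3S)-3-[2,5-bis(benzyloxy)-3,4-dimethoxyphenyl]-6,7,8-trimethoxychroman | COc1c(OC)c(OCc2ccccc2)cc([C@H]2COc3c(cc(OC)c(OC)c3OC)C2)c1OCc1ccccc1
A7 | alternative 2 | 4-{(1E,4S)-4-[2,5-bis(benzyloxy)-3,4-dimethoxyphenyl]-5-[(methanesulfonyl)oxy]pent-1-en-1-yl}-2,3,4-trimethoxycyclobut-2-en-1-one | COC1=C(OC)C(OC)(/C=C/C[C@H](COS(C)(=O)=O)c2cc(OCc3ccccc3)c(OC)c(OC)c2OCc2ccccc2)C1=O
A8 | alternative 3 | (6aS,11aS)-8-hydroxy-2,3,4,9,10-pentamethoxypterocarpan | COc1cc2[C@H]3Oc4c(OC)c(OC)c(O)cc4[C@H]3COc2c(OC)c1OC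
A9 | alternative 3 | 6,7,8-trimethoxy-2H-chromene | COc1cc2C=CCOc2c(OC)c1OC
A10 | alternative 3 | 2,3-dimethoxy-1,4-benzoquinone | COC1=C(OC)C(=O)C=CC1=O
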